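**Assumption:** the target SMILES has no stereodescriptors and no stereocentres. I therefore target the constitution; any planar or conformational chirality of the macrocycle is not specified and is not controlled (racemic).

## Retrosynthetic overview
1. The final product comes from BBr3 demethylation of the ring-A OMe. The ring-C catechol is made just before that by IBX ortho-oxygenation (Pettus) of a ring-C phenol. That phenol is revealed, together with saturation of both bridges, by one global H2/Pd step.
2. **Key disconnection:** the ring D–ring A CH2–CH2 bridge is formed in the last ring closure. This is a ketyl-radical (McMurry) macrocyclisation of a bis-aryl-aldehyde, giving the 18-membered ring as a bis-stilbene.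
3. The dialdehyde comes from double Br→CHO conversion of a dibromo-stilbene. That stilbene is made by Wittig coupling of a ring-B benzyl phosphonium with a ring-C aldehyde, which pre-forms the ring B–ring C bridge.
4. The two diaryl ethers (C–O–D and A–O–B) are made by Cu-catalysed Ullmann coupling from small aryl halides and phenols. The only ring formed is the macrocycle, and it closes last.

## Route

**Step 1**
Reactants: 1 catechol
Product: 2 2,3-dihydroxybenzaldehyde
Conditions: (CH2O)n, MgCl2, Et3N, THF, reflux
Reagents that add atoms: paraformaldehyde, C=O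
Why: Casnati–Skattebøl ortho-formylation through a Mg-phenoxide chelate is ortho-selective. It installs the ring-C carbon handle next to the oxygen that will carry ring D.

**Step 2**
Reactants: 2
Product: 3 3-(benzyloxy)-2-hydroxybenzaldehyde
Conditions: BnBr (1.05 equiv), K2CO3, acetone, 50 °C
Reagents that add atoms: benzyl bromide, BrCc1ccccc1
Why: Williamson etherification is selective for the free 3-OH. The 2-OH is hydrogen-bonded to the CHO, so the oxygen that must be arylated is left free and the other one is protected.

**Step 3**
Reactants: 3; 4 1-bromo-3-iodobenzene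
Product: 5 3-(benzyloxy)-2-(3-bromophenoxy)benzaldehyde
Conditions: CuI (10 mol%), picolinic acid (20 mol%), K3PO4, DMSO, 90 °C
Reagents that add atoms: none
Why: Ullmann-type Cu-catalysed C–O coupling reacts at C–I over C–Br and tolerates hindered ortho-substituted phenols. The remaining Br is the later handle for ring-D formylation.

**Step 4**
Reactants: 6 4-bromophenol
Product: 7 4-bromo-2-iodophenol
Conditions: NIS, MeCN, cat. TsOH, rt
Reagents that add atoms: N-iodosuccinimide, O=C1CCC(=O)N1I
Why: electrophilic iodination goes ortho to OH because the para position is blocked.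

**Step 5**
Reactants: 7
Product: 8 4-bromo-2-iodo-1-methoxybenzene
Conditions: MeI, K2CO3, acetone, rt
Reagents that add atoms: iodomethane, CI
Why: Williamson O-methylation gives a ring-A oxygen that survives the organolithium, Ti(0) and IBX steps.

**Step 6**
Reactants: 8; 9 p-cresol
Product: 10 4-bromo-1-methoxy-2-(4-methylphenoxy)benzene
Conditions: CuI (10 mol%), N,N-dimethylglycine (30 mol%), Cs2CO3, dioxane, 90 °C
Reagents that add atoms: none
Why: Ullmann diaryl ether formation occurs chemoselectively at the ortho C–I. The C–Br para to OMe is kept as the ring-A handle.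

**Step 7**
Reactants: 10
Product: 11 4-bromo-2-[4-(bromomethyl)phenoxy]-1-methoxybenzene
Conditions: NBS (1.0 equiv), AIBN, PhCF3, 80 °C
Reagents that add atoms: N-bromosuccinimide, O=C1CCC(=O)N1Br
Why: Wohl–Ziegler radical benzylic bromination. The only benzylic C–H bonds are on the ring-B methyl group at this stage.

**Step 8**
Reactants: 11; 5
Product: 12 stilbene (E/Z mixture) COc1ccc(Br)cc1Oc1ccc(C=Cc2cccc(OCc3ccccc3)c2Oc2cccc(Br)c2)cc1
Conditions: PPh3, toluene, 80 °C; then t-BuOK, THF, 0 °C, add 5, warm to rt (one pot)
Reagents that add atoms: none (PPh3, P(c1ccccc1)(c1ccccc1)c1ccccc1, is lost as Ph3P=O)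
Why: Wittig olefination builds the ring B–ring C bridge. The E/Z mixture is immaterial because the alkene is hydrogenated in step 11, and no stereocentre is formed.

**Step 9**
Reactants: 12
Product: 13 dialdehyde COc1ccc(C=O)cc1Oc1ccc(C=Cc2cccc(OCc3ccccc3)c2Oc2cccc(C=O)c2)cc1
Conditions: t-BuLi (4.4 equiv), THF, –78 °C, 10 min; then DMF, –78 °C → rt
Reagents that add atoms: DMF, CN(C)C=O
Why: double Br/Li exchange followed by Bouveault formylation turns both aryl bromides (ring A and ring D) into the two aldehydes needed for ring closure. Exchange at –78 °C is much faster than attack on the OBn group or the stilbene.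

**Step 10 (key step)**
Reactants: 13
Product: 14 macrocyclic bis-stilbene COc1ccc2cc1Oc1ccc(cc1)C=Cc1cccc(OCc3ccccc3)c1Oc1cccc(c1)C=C2
Conditions: TiCl4, Zn, pyridine, THF, reflux; substrate added by syringe pump over 16 h (~2 mM)
Reagents that add atoms: none
Why: McMurry coupling. Single-electron transfer from low-valent Ti gives two ketyl radical anions, which couple (radical–radical pinacol C–C bond formation) and are then deoxygenated to the alkene. Under pseudo-high dilution this closes the 18-membered ring and forms the ring D–ring A bridge. No stereocentre is created, and the new C=C geometry is irrelevant because it is reduced in step 11.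

**Step 11**
Reactants: 14
Product: 15 COc1ccc2cc1Oc1ccc(cc1)CCc1cccc(O)c1Oc1cccc(c1)CC2
Conditions: H2 (3 atm), 10% Pd/C, THF/EtOH, rt
Reagents that add atoms: none (H2 adds only hydrogens)
Why: hydrogenation reduces both stilbene C=C bonds to the CH2CH2 bridges, and hydrogenolysis removes the ring-C benzyl ether. The diaryl ethers and the OMe are unaffected.

**Step 12**
Reactants: 15
Product: 16 COc1ccc2cc1Oc1ccc(cc1)CCc1ccc(O)c(O)c1Oc1cccc(c1)CC2
Conditions: IBX, DMF, rt; then aq Na2S2O4, rt (one pot, degassed)
Reagents that add atoms: IBX, OC(=O)c1ccccc1I(=O)=O (supplies the new oxygen)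
Why: Pettus IBX ortho-oxygenation of the free phenol. The ortho position bearing the aryloxy group is blocked, so oxidation occurs only at the free ortho C–H (C4), giving an o-quinone. Dithionite reduces it to the catechol. Ring A is still OMe-protected, so only one phenol is oxidised.

**Step 13**
Reactants: 16
Product: 17 marchantin H (target)
Conditions: BBr3 (5 equiv), CH2Cl2, –78 → 0 °C; quench with MeOH
Reagents that add atoms: none (BBr3 removes the methyl group; the O–H comes from work-up)
Why: BBr3 cleaves the aryl methyl ether selectively. The diaryl ethers and the catechol survive at low temperature.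

## Compound list
1 | catechol | Oc1ccccc1O | starting material
2 | 2,3-dihydroxybenzaldehyde | O=Cc1cccc(O)c1O | intermediate
3 | 3-(benzyloxy)-2-hydroxybenzaldehyde | O=Cc1cccc(OCc2ccccc2)c1O | intermediate
4 | 1-bromo-3-iodobenzene | Brc1cccc(I)c1 | starting material
5 | 3-(benzyloxy)-2-(3-bromophenoxy)benzaldehyde | O=Cc1cccc(OCc2ccccc2)c1Oc1cccc(Br)c1 | intermediate
6 | 4-bromophenol | Oc1ccc(Br)cc1 | starting material
7 | 4-bromo-2-iodophenol | Oc1ccc(Br)cc1I | intermediate
8 | 4-bromo-2-iodo-1-methoxybenzene | COc1ccc(Br)cc1I | intermediate
9 | p-cresol | Cc1ccc(O)cc1 | starting material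
10 | 4-bromo-1-methoxy-2-(4-methylphenoxy)benzene | COc1ccc(Br)cc1Oc1ccc(C)cc1 | intermediate
11 | 4-bromo-2-[4-(bromomethyl)phenoxy]-1-methoxybenzene | COc1ccc(Br)cc1Oc1ccc(CBr)cc1 | intermediate
12 | dibromo-stilbene (E/Z) | COc1ccc(Br)cc1Oc1ccc(C=Cc2cccc(OCc3ccccc3)c2Oc2cccc(Br)c2)cc1 | intermediate
13 | dialdehyde | COc1ccc(C=O)cc1Oc1ccc(C=Cc2cccc(OCc3ccccc3)c2Oc2cccc(C=O)c2)cc1 | intermediate
14 | macrocyclic bis-stilbene | COc1ccc2cc1Oc1ccc(cc1)C=Cc1cccc(OCc3ccccc3)c1Oc1cccc(c1)C=C2 | intermediate
15 | macrocyclic phenol (OMe) | COc1ccc2cc1Oc1ccc(cc1)CCc1cccc(O)c1Oc1cccc(c1)CC2 | intermediate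
16 | macrocyclic catechol (OMe) | COc1ccc2cc1Oc1ccc(cc1)CCc1ccc(O)c(O)c1Oc1cccc(c1)CC2 | intermediate
17 | marchantin H | Oc1ccc2cc1Oc1ccc(cc1)CCc1ccc(O)c(O)c1Oc1cccc(c1)CC2 | target

**Total steps:** 13. **Longest linear sequence:** 10 steps (6 → 7 → 8 → 10 → 11 → 12 → 13 → 14 → 15/16 → 17).

**Three steps most likely to fail:**
1. **Step 10, McMurry macrocyclisation.** Risks are oligomerisation, over-reduction, and strain from the rigid p-phenylene/stilbene unit. Fallback: reduce 13 with NaBH4, convert the diol to the bis(benzylic bromide) with PBr3, and close the ring by a Zn/Ni or SmI2 benzylic-radical Wurtz homocoupling, which forms the CH2–CH2 bond directly and needs no hydrogenation of the new bridge.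
2. **Step 9, double Br/Li exchange and formylation** on a substrate containing a stilbene and benzyl ether. Fallback: Pd-catalysed reductive formylation of both aryl bromides (Pd(OAc)2/cataCXium A, CO/H2), which avoids organolithiums.
3. **Step 12, late-stage IBX ortho-oxygenation** on the macrocycle, where over-oxidation or low regioselectivity is possible. Fallback: install the C4 oxygen at the start. Dakin oxidation of 2 gives pyrogallol, Vilsmeier formylation gives 2,3,4-trihydroxybenzaldehyde, and selective 3,4-bis-O-benzylation gives the ring-C aldehyde, so step 12 is no longer needed.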